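All runs are calculated from invented constants.

**Reading time.** At 5.0 min for larch and 10 min for maple the product is counted, so the question is how much of each charge has arrived by then.

the same everywhere: free catalyst 2.5 µM; second catalyst 50 µM

|  | starting material | coupling partner | protic impurity | remark | time |
|---|---|---|---|---|---|
| noon | 5 mM | 7.5 mM | 1.1 mM | run made earlier |  |
| midnight | 5 mM | 7.5 mM | 2.3 mM | run made earlier |  |
| autumn | 3.4 mM | 7.5 mM | 1.5 mM | run made earlier |  |
| larch | 1.2 mM | 7.50 mM | 0.800 mM |  | 5.0 min |
| maple | 5.0 mM | 7.50 mM | 1.50 mM |  | 10 min |

- noon (time / min: product / %, starting material / %): 0.667: 9.5, 51.2; 2.00: 31.6, 31.2; 3.00: 42.2, 23.2; 5.00: 54.2, 13.4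
- midnight (time / min: product / %, starting material / %): 0.417: 4.3, 54.9; 1.00: 14.1, 35.7; 2.00: 27.5, 22.7; 5.00: 45.0, 9.2
- autumn (time / min: product / %, starting material / %): 1.33: 20.6, 31.9; 2.50: 33.6, 19.8; 4.00: 45.6, 12.0; 5.00: 49.3, 9.1

(readings scatter by 0.5 percentage points)



1. which of the two ends with the higher amount of product, in percent of the starting material charged ("neither" if they lie within 2 percentage points) (larch / maple / neither)
2. product at the end, in percent of the starting material charged, larch
3. product at the end, in percent of the starting material charged, maple

**Main step.** Between its last readings the noon flask gains product at 0.328 min⁻¹ per fraction of starting material visible, and the autumn flask, between its own, at 0.435 min⁻¹. Dividing also by the fraction of coupling partner left, reckoned from the product made, gives 0.483 min⁻¹ for noon and 0.535 min⁻¹ for autumn, a narrower gap. This reading, with noon's value carried on, is the product constant: product gained per minute, per fraction of starting material visible and per fraction of coupling partner left, a pseudo-first-order constant while the partner stays near its charge. A bare exponential in this constant, with the partner held, reckons 91.1% for larch at its time of reading; that is a first figure of this reckoning and no more, since it counts the visible starting material as the whole of what remains to react.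

**Adding impurity.** If all that autumn leaves unaccounted was quenched, its impurity averages 52.9% of its charge, as much as larch holds at the start. Autumn's curve therefore stands in for larch, and the figure drops to 49.3%.

**Adding partner drain.** Autumn keeps on average 88.8% of its partner and larch 96.1%, so the reckoning here gives larch 53.3%.

**Maple reckoned.** Between noon and midnight, maple's impurity gives 51.1% product and 12.0% starting material at 5.00 min. With noon's late decay of 0.274 min⁻¹, the constant adds 12 percentage points, giving 63.1%.

**The forecast.** It names maple, with 29% for larch and 62% for maple, on the ground that “The missing material looks roughly stoichiometric with impurity”. Its maple stands close to the reckoning here, but its larch stands far lower.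

    starting material + protic impurity → quenched substrate (k = 5.53 M⁻¹ s⁻¹)
    starting material + free catalyst ⇌ free catalyst + open intermediate (K = 0.840, k = 7970 M⁻¹ s⁻¹)
    coupling partner + catalyst intermediate → second catalyst + product (k = 1490 M⁻¹ s⁻¹)
    second catalyst + open intermediate ⇌ catalyst intermediate (K = 23.0 M⁻¹, k = 12800 M⁻¹ s⁻¹)

**The result.** Larch gives 56.1% and maple 63.7%, so maple ends higher. At 5.00 min larch holds 29.2% quenched substrate, with 56.2% of its impurity still present. From 2.50 min to 5.00 min the product constant reckons 17 points for larch, which gains 17 points. From 5.00 min to 10.0 min it reckons 13 points for maple, which gains 13 points.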